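**Retrosynthetic overview**

- The target is a 5-alkylresorcinol: ring carbons C1 and C3 carry OH, C5 carries the chain C1′–C17′ (carbinol C15′, S). The two oxygens and the alkyl group are mutually meta, which is the pattern a 3-alkylcyclobutenone (supplying C1, C4, C5, C6) and an oxygenated alkyne (supplying C2, C3) give by connectivity alone.
- End game: methanolysis of a C15′ acetate and cleavage of a C3 ethyl ether lead back to the benzannulation product.
- Key disconnection: ring bonds C1–C2 and C3–C4 (with C6–C1 broken and re-formed) lead back to the 3-alkylcyclobutenone and ethoxyethyne. This closes the benzene ring, the second ring formed.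
- The cyclobutenone (the four-membered ring, formed first) comes from a terminal alkyne and dichloroketene by [2+2] cycloaddition (bonds C4–C1 and C5–C6), then dechlorination. The alkyne carbons become C4 and C5.
- The terminal alkynyl acetate comes from zipper isomerisation of the internal alkynol made from 1-pentadecyne and (S)-1,2-epoxybutane (bond C13′–C14′). C15′ is taken from the chiral pool and no bond to it is broken afterwards.

Key step: step 6

Remark on the chemistry (assumptions): ethoxyethyne is used as the commercial solution in hexanes. Locants are as defined above. The descriptor at C15′ stays S from compound 1 to the target because the ranking O > long chain > ethyl holds in every intermediate.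

**Route**

Step 1
Reactants: 1 (S)-1,2-epoxybutane; 2 1-pentadecyne
Product: 4 (3S)-nonadec-5-yn-3-ol, via lithium pentadec-1-yn-1-ide 3 (not isolated)
Conditions: n-BuLi, THF, −78 °C; then BF3·OEt2, then 1, −78 °C; aq NH4Cl
Reagents that add atoms: none
Why: Yamaguchi–Hirao alkynylation, in which the BF3-activated epoxide is opened by the lithium acetylide in an SN2 attack at the unsubstituted CH2 terminus, so the C–O bond at the stereocentre is never broken and the S configuration of 1 passes unchanged into C15′.

Step 2
Reactants: 4 (3S)-nonadec-5-yn-3-ol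
Product: 6 (3S)-nonadec-18-yn-3-ol, via dipotassium alkoxide acetylide 5 (not isolated)
Conditions: KNH(CH2)3NH2 (from KH, H2N(CH2)3NH2), H2N(CH2)3NH2, 0 °C → rt; then H2O
Reagents that add atoms: none
Why: Alkyne zipper isomerisation, in which repeated propargyl/allenyl deprotonation and reprotonation walk the triple bond along the methylene chain until irreversible formation of the terminal acetylide stops it, while the C3 alkoxide blocks migration through the carbinol carbon and keeps that centre configurationally intact.

Step 3
Reactants: 6 (3S)-nonadec-18-yn-3-ol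
Product: 7 (3S)-nonadec-18-yn-3-yl acetate
Conditions: Ac2O, pyridine, DMAP (cat.), CH2Cl2, 0 °C → rt
Reagents that add atoms: acetic anhydride, CC(=O)OC(C)=O
Why: DMAP-catalysed acylation of the secondary alcohol without touching C15′, needed because the acid chloride and zinc chloride of the next step would acylate or ionise a free carbinol.

Step 4
Reactants: 7 (3S)-nonadec-18-yn-3-yl acetate; 8 trichloroacetyl chloride
Product: 10 (3S)-17-(4,4-dichloro-3-oxocyclobut-1-en-1-yl)heptadecan-3-yl acetate, via dichloroketene 9 (not isolated)
Conditions: Zn–Cu couple, Et2O/DME, slow addition of 8, rt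
Reagents that add atoms: none
Why: Ketene–alkyne [2+2] cycloaddition, in which dichloroketene made by zinc dechlorination of 8 bonds through its carbonyl carbon to the nucleophilic terminal CH of the alkyne to give the 3-alkyl-4,4-dichlorocyclobutenone, with DME sequestering ZnCl2 so that ketene polymerisation and attack on the acetate are held back.

Step 5
Reactants: 10 (3S)-17-(4,4-dichloro-3-oxocyclobut-1-en-1-yl)heptadecan-3-yl acetate
Product: 11 (3S)-17-(3-oxocyclobut-1-en-1-yl)heptadecan-3-yl acetate
Conditions: Zn dust, AcOH, TMEDA, EtOH, 0 °C → rt
Reagents that add atoms: none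
Why: Reductive dechlorination of the α,α-dichloroketone by zinc with acetic acid as proton source, buffered by TMEDA to protect the sensitive cyclobutenone; any 2,4-dichloro isomer from allylic chlorine shift converges on the same product, and the acetate and C15′ are untouched.

Step 6
Reactants: 11 (3S)-17-(3-oxocyclobut-1-en-1-yl)heptadecan-3-yl acetate; 12 ethoxyethyne
Product: 17 (3S)-17-(3-ethoxy-5-hydroxyphenyl)heptadecan-3-yl acetate, via vinylketene 13 (not isolated), via 4-vinylcyclobutenone 14 (not isolated), via dienylketene 15 (not isolated), via cyclohexadienone 16 (not isolated)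
Conditions: 12 (3 equiv), toluene, 80 °C, sealed tube, Ar
Reagents that add atoms: none
Why: Heating opens cyclobutenone 11 by four-electron conrotatory electrocyclic cleavage of its C(=O)–CH2 bond (ring bond C1–C6) to vinylketene 13, whose ketene C=C adds ethoxyethyne in a [2+2] cycloaddition (bonds C1–C2 and C3–C4) to 4-vinylcyclobutenone 14; a second, reversible four-electron opening gives dienylketene 15, and only the isomer with the vinyl group cis to the ketene can close, so the equilibrium drains through it. The closest known reaction type is the Danheiser benzannulation of 3-substituted cyclobutenones with alkoxy- and siloxyalkynes, applied here to an unbranched 3-alkyl case. The one ring closed, the benzene ring, is formed by six-electron disrotatory electrocyclisation of 15, which re-forms C6–C1 and gives cyclohexadienone 16, and 16 tautomerises irreversibly to phenol 17. No stereocentre is created (the sp3 ring carbon of 14 is transient), and C15′, fourteen methylenes away and under neutral conditions, is not affected. The selectivity required is the regiochemistry of the [2+2] step: the ynol ether is nucleophilic at its CH carbon and the ketene electrophilic at its carbonyl carbon, so C1 bonds to the alkyne CH and the ethoxy group lands on C3, meta to both the hydroxyl and the chain, while the single C3 substituent of the cyclobutenone fixes the chain at C5. Working at 80 °C with excess alkyne in a closed vessel should keep the bimolecular capture ahead of retro-ene loss of ethylene from ethoxyethyne and of vinylketene self-reaction.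

Step 7
Reactants: 17 (3S)-17-(3-ethoxy-5-hydroxyphenyl)heptadecan-3-yl acetate
Product: 18 (3S)-17-(3,5-dihydroxyphenyl)heptadecan-3-yl acetate
Conditions: BBr3 (4 equiv), CH2Cl2, −78 → 0 °C; then ice-water
Reagents that add atoms: none
Why: Lewis-acid ether cleavage, in which BBr3 coordinates the aryl ether oxygen and bromide removes the primary ethyl group by SN2 (the free phenol travels as its aryloxydibromoborane and returns on hydrolysis); between −78 and 0 °C this should be faster than any C–O scission of the secondary acetate, so C15′ is not exposed to bromide.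

Step 8
Reactants: 18 (3S)-17-(3,5-dihydroxyphenyl)heptadecan-3-yl acetate
Product: 19 Hansfordiol C, 5-[(15S)-15-hydroxyheptadecyl]benzene-1,3-diol
Conditions: K2CO3, MeOH (degassed), rt; then aq NH4Cl
Reagents that add atoms: none
Why: Base-catalysed transesterification (methanolysis) of the secondary acetate at the acyl carbon, with no bond to C15′ broken, so the S configuration is retained; degassed solvent protects the electron-rich resorcinol from air oxidation.

**Compound list**

1 | (S)-1,2-epoxybutane | CC[C@H]1CO1 | starting material
2 | 1-pentadecyne | C#CCCCCCCCCCCCCC | starting material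
3 | lithium pentadec-1-yn-1-ide | [Li]C#CCCCCCCCCCCCCC | intermediate
4 | (3S)-nonadec-5-yn-3-ol | CC[C@H](O)CC#CCCCCCCCCCCCCC | intermediate
5 | dipotassium alkoxide acetylide of (3S)-nonadec-18-yn-3-ol | CC[C@H]([O-])CCCCCCCCCCCCCCC#[C-].[K+].[K+] | intermediate
6 | (3S)-nonadec-18-yn-3-ol | CC[C@H](O)CCCCCCCCCCCCCCC#C | intermediate
7 | (3S)-nonadec-18-yn-3-yl acetate | CC[C@H](OC(C)=O)CCCCCCCCCCCCCCC#C | intermediate
8 | trichloroacetyl chloride | ClC(=O)C(Cl)(Cl)Cl | starting material
9 | dichloroketene | O=C=C(Cl)Cl | intermediate
10 | (3S)-17-(4,4-dichloro-3-oxocyclobut-1-en-1-yl)heptadecan-3-yl acetate | CC[C@H](OC(C)=O)CCCCCCCCCCCCCCC1=CC(=O)C1(Cl)Cl | intermediate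
11 | (3S)-17-(3-oxocyclobut-1-en-1-yl)heptadecan-3-yl acetate | CC[C@H](OC(C)=O)CCCCCCCCCCCCCCC1=CC(=O)C1 | intermediate
12 | ethoxyethyne | CCOC#C | starting material
13 | vinylketene, (3S)-18-methylidene-20-oxoicos-19-en-3-yl acetate | CC[C@H](OC(C)=O)CCCCCCCCCCCCCCC(=C)C=C=O | intermediate
14 | 4-vinylcyclobutenone, (3S)-18-(2-ethoxy-4-oxocyclobut-2-en-1-yl)nonadec-18-en-3-yl acetate (both epimers at the ring CH) | CC[C@H](OC(C)=O)CCCCCCCCCCCCCCC(=C)C1C(OCC)=CC1=O | intermediate
15 | dienylketene, (3S,19E)-20-ethoxy-18-methylidene-22-oxodocosa-19,21-dien-3-yl acetate | CC[C@H](OC(C)=O)CCCCCCCCCCCCCCC(=C)/C=C(OCC)\C=C=O | intermediate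
16 | cyclohexadienone, (3S)-17-(3-ethoxy-5-oxocyclohexa-1,3-dien-1-yl)heptadecan-3-yl acetate | CC[C@H](OC(C)=O)CCCCCCCCCCCCCCC1=CC(OCC)=CC(=O)C1 | intermediate
17 | (3S)-17-(3-ethoxy-5-hydroxyphenyl)heptadecan-3-yl acetate | CC[C@H](OC(C)=O)CCCCCCCCCCCCCCc1cc(O)cc(OCC)c1 | intermediate
18 | (3S)-17-(3,5-dihydroxyphenyl)heptadecan-3-yl acetate | CC[C@H](OC(C)=O)CCCCCCCCCCCCCCc1cc(O)cc(O)c1 | intermediate
19 | Hansfordiol C, 5-[(15S)-15-hydroxyheptadecyl]benzene-1,3-diol | CC[C@H](O)CCCCCCCCCCCCCCc1cc(O)cc(O)c1 | target

**Totals**

Total step count: 8. Longest linear sequence: 8 steps (from 1 and 2 to 19).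

**Steps most likely to fail**

1. Step 6 (benzannulation). What may go wrong: retro-ene loss of ethylene from ethoxyethyne to ketene before it is captured, oligomerisation of the vinylketene, and O-acylation of the product phenol by the vinylketene, all of which lower throughput.
Fallback, from 1 back to 19, assembling the arene by cross-coupling instead of building it: 1-tridecyne (C#CCCCCCCCCCCC) is deprotonated with n-BuLi to lithium tridec-1-yn-1-ide F1, which opens (S)-1,2-epoxybutane 1 under BF3·OEt2 in THF at −78 °C to give (3S)-heptadec-5-yn-3-ol F2. Zipper isomerisation with KNH(CH2)3NH2 gives, through the dipotassium alkoxide acetylide F3, (3S)-heptadec-16-yn-3-ol F4. Sonogashira coupling of F4 with 1,3-bis(benzyloxy)-5-bromobenzene (Brc1cc(OCc2ccccc2)cc(OCc2ccccc2)c1; Pd(PPh3)2Cl2, CuI, Et3N, 70 °C) gives (3S)-17-[3,5-bis(benzyloxy)phenyl]heptadec-16-yn-3-ol F5. Hydrogenation over Pd/C (H2, EtOAc/EtOH) saturates the alkyne and removes both benzyl ethers, arriving at 19.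

2. Step 7 (ether cleavage). What may go wrong: Lewis-acid activation of the acetate carbonyl followed by bromide substitution or elimination at C15′ (loss or scrambling of the stereocentre), or incomplete removal of the ethyl group if the mixture is kept cold enough to spare the ester.
Fallback, from 17 back to 19, with the order reversed so that no ester is present when the Lewis acid is used, and with a reagent specific for primary alkyl aryl ethers: methanolysis of 17 (K2CO3, MeOH, rt) gives 3-ethoxy-5-[(15S)-15-hydroxyheptadecyl]phenol F6. BCl3 with n-Bu4NI in CH2Cl2 (−78 → 0 °C) then removes the ethyl group by iodide attack on the boron-activated ether, while the secondary carbinol rides through as a chloroborate that water returns to the alcohol, giving 19.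

3. Step 4 (dichloroketene cycloaddition). What may go wrong: zinc chloride-promoted polymerisation of dichloroketene outrunning its addition to the unactivated alkyne, and loss of material through chlorine migration and hydrolysis of the dichloro adduct.
Fallback, from 7 back to 11, bypassing 10 and step 5: N,N-dimethylacetamide (CC(=O)N(C)C) with Tf2O and 2,4,6-collidine in ClCH2CH2Cl at reflux generates N,N-dimethylketeniminium triflate F7. This adds to alkyne 7 in a Ghosez keteniminium [2+2] cycloaddition, with the same regiochemistry as the ketene, to give the cyclobuteniminium triflate F8. Hydrolysis with aqueous NaHCO3 gives cyclobutenone 11 directly.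

**Further compounds**

F1 | step 6 | lithium tridec-1-yn-1-ide | [Li]C#CCCCCCCCCCCC
F2 | step 6 | (3S)-heptadec-5-yn-3-ol | CC[C@H](O)CC#CCCCCCCCCCCC
F3 | step 6 | dipotassium alkoxide acetylide of (3S)-heptadec-16-yn-3-ol | CC[C@H]([O-])CCCCCCCCCCCCC#[C-].[K+].[K+]
F4 | step 6 | (3S)-heptadec-16-yn-3-ol | CC[C@H](O)CCCCCCCCCCCCC#C
F5 | step 6 | (3S)-17-[3,5-bis(benzyloxy)phenyl]heptadec-16-yn-3-ol | CC[C@H](O)CCCCCCCCCCCCC#Cc1cc(OCc2ccccc2)cc(OCc2ccccc2)c1
F6 | step 7 | 3-ethoxy-5-[(15S)-15-hydroxyheptadecyl]phenol | CC[C@H](O)CCCCCCCCCCCCCCc1cc(O)cc(OCC)c1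
F7 | step 4 | N,N-dimethylketeniminium trifluoromethanesulfonate | C=C=[N+](C)C.[O-]S(=O)(=O)C(F)(F)F
F8 | step 4 | N-{3-[(15S)-15-acetoxyheptadecyl]cyclobut-2-en-1-ylidene}-N-methylmethanaminium trifluoromethanesulfonate | CC[C@H](OC(C)=O)CCCCCCCCCCCCCCC1=CC(=[N+](C)C)C1.[O-]S(=O)(=O)C(F)(F)F
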